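Readings and results were generated by integration for substances that don't exist, noise included.

In the larch run, starting material read 53.7% after 6.00 h and in the alder run 52.7%, while target read only 1.6% and 0.3%. What had gone had not become target.

| setting | larch | alder | winter | midnight |
|---|---|---|---|---|
| starting material | 20 mM | 20 mM | 20 mM | 20 mM |
| partner | 20 mM | 20 mM | 20.0 mM | 20.0 mM |
| second reagent | 12 mM | 12 mM | 12.0 mM | 12.0 mM |
| third reagent | 28 mM | 76 mM | 120 mM | 40.0 mM |
| protic impurity | 10 mM | 10 mM | 10.0 mM | 10.0 mM |
| remark | run made earlier | run made earlier |  |  |
| time |  |  | 15 h | 50 h |

| run | time / h | target / % | starting material / % |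
|---|---|---|---|
| larch | 3.00 | 0 | 70.0 |
| larch | 4.00 | 1.3 | 61.6 |
| larch | 6.00 | 1.6 | 53.7 |
| larch | 10.0 | 0.2 | 41.2 |
| larch | 15.0 | 5.9 | 30.4 |
| larch | 25.0 | 9.8 | 18.9 |
| larch | 40.0 | 22.2 | 14.5 |
| alder | 3.00 | 0.3 | 71.0 |
| alder | 4.00 | 0 | 64.2 |
| alder | 6.00 | 0.3 | 52.7 |
| alder | 10.0 | 2.9 | 40.9 |
| alder | 15.0 | 9.0 | 31.8 |
| alder | 25.0 | 16.7 | 18.5 |
| alder | 40.0 | 24.4 | 11.1 |

(readings scatter by 1 percentage point)



* which one finishes higher in amount of target, in percent of the starting material charged ("neither" within 2 percentage points) (winter / midnight / neither)
* amount of target at the end, in percent of the starting material charged, winter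
* amount of target at the end, in percent of the starting material charged, midnight

I ranked the time scales. On the first rung, starting material fell within hours. On the second, target stayed low: at 10.0 h it read 0.2% in larch and 2.9% in alder. The third rung was slower. From 15.0 h to 40.0 h the two runs gained 16 percentage points of target on average, while the pool that was neither starting material nor target averaged 62.7%. I divided that pool by its rate of turning into target:

62.7% × 25.0 h / 16 points = 98.9 h

This is my holding time: the pool over the rate at which it yields target. [third reagent] could not be ignored: at 25.0 h, larch with 28 mM read 9.8%, less than alder with 76 mM at 16.7%, and at 40.0 h they read 22.2% and 24.4%. Midnight's 40.0 mM is above larch's charge and below alder's, so I took the two runs together as a rough stand-in. For midnight I started from the mean of those two readings and added the last stretch: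

23.3% + 62.7% × 10.0 h / 98.9 h = 29.6%

Winter stops at 15 h, shorter than the holding time, and alder's [third reagent] is nearer winter's than larch's is, so I took alder's reading at that time, 9.0%, as my winter figure.

The forecast said midnight, with 11% for winter and 29% for midnight: “Most material therefore sits in an intermediate, and the later step is slow”. My winter figure was lower than its own.

The flask gave midnight, with 9.14% for winter and 28.8% for midnight.

    starting material + partner → intermediate A (k = 0.0930 /M/min)
    second reagent + intermediate A → intermediate B (k = 0.0380 /M/min)
    third reagent + intermediate B → target (k = 0.0570 /M/min)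
    starting material + protic impurity → quenched substrate (k = 0.0480 /M/min)
    partner ⇌ dormant form (K = 0.920, k = 5.80 × 10⁻⁴ /min)

By 25.0 h in midnight, the step to intermediate A had 90% of its turnover behind it, and the step to target 47%. So in midnight's first half the filling of the pool ran ahead of its emptying, and intermediate A, the resting state, stood at 32.0% at the end. Over midnight's second half the holding time came to 106 h. With all amounts held, winter's answer moved by 5 points when read at 9.29 h or 20.8 h.

For midnight read at 4.0 d, the holding time gave 58.2%. The flask gave 42.9%, so over that stretch the quotient was 193 h, twice the value from the runs.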